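Helenien is cut at C11=C12 and C11'=C12' into a beta C15 phosphonium salt, the C10 trienedial and an epsilon C15 phosphonium salt made from (R)-α-ionone. Everything hinges on the beta ring (C1–C6): its fully substituted C5=C6 double bond lies next to the gem-dimethyl carbon C1 and carries the C7=C8 unit on C6, a ring-alkene-plus-vinyl diene of the kind an enyne gives on exo metathesis. A single ruthenium-catalysed isomerisation thus makes the ring, C5=C6 and C7=C8 from an open chain whose C3 carbinol is already in place. That chain is the TBS ether of (R)-2,6,6-trimethyloct-1-en-7-yn-4-ol, a 1,7-enyne with a terminal alkyne on the quaternary carbon and a methallyl alkene.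

Key step: step 5

Assumption: (R)-α-ionone of high enantiomeric purity (fermentation-derived natural grade) is taken as purchasable; atoms are numbered as in carotenoids (C1 to C20 for the beta half, primed numbers for the epsilon half).

Step 1
Reactants: 1 2,2-dimethylpent-4-enal; 2 dimethyl (1-diazo-2-oxopropyl)phosphonate
Product: 3 3,3-dimethylhex-5-en-1-yne
Conditions: K2CO3, MeOH, 0 °C → rt
Reagents that add atoms: dimethyl (1-diazo-2-oxopropyl)phosphonate (2), COP(=O)(OC)C(=[N+]=[N-])C(C)=O
Why: Ohira–Bestmann (Seyferth–Gilbert) homologation: methanolysis of 2 releases the diazomethylphosphonate anion, which olefinates the non-enolisable aldehyde and, after loss of N2 and a 1,2-hydrogen shift of the alkylidene carbene, leaves the terminal alkyne; the volatile enyne is carried on as a pentane solution.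

Step 2
Reactants: 3 3,3-dimethylhex-5-en-1-yne
Product: 5 3,3-dimethylpent-4-ynal, via secondary ozonide 4 (not isolated)
Conditions: O3, CH2Cl2/pentane, −78 °C, Sudan Red 7B end point; then Me2S, −78 °C → rt
Reagents that add atoms: ozone, [O-][O+]=O
Why: Ozonolysis with reductive work-up: ozone adds to the monosubstituted alkene much faster than to the terminal alkyne, the dye end point stops the gas flow before the alkyne is attacked, and Me2S reduces the ozonide to the aldehyde.

Step 3
Reactants: 5 3,3-dimethylpent-4-ynal; 6 2-methylallylmagnesium chloride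
Product: 8 (R)-2,6,6-trimethyloct-1-en-7-yn-4-ol, via diisopinocampheylborinate ester 7 (not isolated)
Conditions: (+)-Ipc2BOMe, 6, Et2O/THF, −78 °C → rt; then 5, −78 °C; then NaOH, H2O2, 0 °C → rt
Reagents that add atoms: 2-methylallylmagnesium chloride (6), CC(=C)C[Mg]Cl
Why: Brown asymmetric allylboration with a methallyl group: the (+)-Ipc2B reagent (from (−)-α-pinene) delivers the methallyl unit through a closed chair transition state to the Re face of the aldehyde, which sets the carbinol carbon (C3 of the carotenoid) as R, and the Grignard reagent is fully consumed in making the borane, so the alkyne C–H is not deprotonated.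

Step 4
Reactants: 8 (R)-2,6,6-trimethyloct-1-en-7-yn-4-ol
Product: 9 tert-butyldimethyl{[(4R)-2,6,6-trimethyloct-1-en-7-yn-4-yl]oxy}silane
Conditions: TBSCl, imidazole, DMF, rt
Reagents that add atoms: tert-butyldimethylsilyl chloride, CC(C)(C)[Si](C)(C)Cl
Why: Standard silylation of a secondary alcohol (imidazole-activated silyl chloride); the bulky ether keeps the oxygen from binding ruthenium in step 5 and survives steps 5 to 7.

Step 5
Reactants: 9 tert-butyldimethyl{[(4R)-2,6,6-trimethyloct-1-en-7-yn-4-yl]oxy}silane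
Product: 10 tert-butyldimethyl{[(1R)-3,5,5-trimethyl-4-vinylcyclohex-3-en-1-yl]oxy}silane
Conditions: RuCl2(=CHPh)(PCy3)(H2IMes) (second-generation Grubbs catalyst, 10 mol%), ethylene (1 atm), toluene (0.01 M), 80 °C
Reagents that add atoms: none
Why: Ethylene converts the precatalyst into Ru=CH2, which exchanges with the 1,1-disubstituted alkene to put ruthenium on C5; this alkylidene adds across C6≡C7 through a ruthenacyclobutene so that C5 bonds to C6, and the C7 vinylcarbene left behind is cleaved by ethylene to give C7=C8 and Ru=CH2 again (the other order of events, methylidene onto the alkyne with ruthenium on C6 followed by closure onto the methallyl group, leads to the same diene). The closest known reaction type is ring-closing enyne metathesis of 1,7-enynes to 1-vinylcyclohexenes under ethylene with N-heterocyclic-carbene ruthenium catalysts, which is also documented for 1,1-disubstituted alkenes that end as fully substituted ring alkenes. The six-membered ring closes in the exo mode, that is, only C6 of the alkyne becomes a ring atom and C7 stays outside. No stereocenter is created, and C3, remote from both reacting sites, is not touched. The step needs exo closure to win over endo closure (which would give a seven-membered ring), over ethylene–alkyne cross-metathesis and over oligomerisation; the smaller ring, the gem-dimethyl group on C1 (it folds the chain and screens the alkyne from bimolecular attack), the bulky silyl ether on C3, high dilution and the ethylene atmosphere (which reopens dimers and keeps the carbene alive) all work in that direction. The methylene lost from C5 returns through the ethylene pool as C8, so the net change is an isomerisation.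

Step 6
Reactants: 10 tert-butyldimethyl{[(1R)-3,5,5-trimethyl-4-vinylcyclohex-3-en-1-yl]oxy}silane; 11 but-3-en-2-one
Product: 12 (3E)-4-[(4R)-4-{[tert-butyl(dimethyl)silyl]oxy}-2,6,6-trimethylcyclohex-1-en-1-yl]but-3-en-2-one
Conditions: 11 (5 equiv), RuCl2(=CH-C6H4-2-OiPr)(H2IMes) (second-generation Hoveyda–Grubbs catalyst, 5 mol%), CH2Cl2, 40 °C
Reagents that add atoms: but-3-en-2-one (11), CC(=O)C=C
Why: Olefin cross-metathesis: the crowded monosubstituted vinyl group does not dimerise and exchanges with the electron-poor enone, the fully substituted ring alkene is inert, and the conjugated E enone is the thermodynamic product.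

Step 7
Reactants: 12 (3E)-4-[(4R)-4-{[tert-butyl(dimethyl)silyl]oxy}-2,6,6-trimethylcyclohex-1-en-1-yl]but-3-en-2-one; 13 vinylmagnesium bromide
Product: 14 (1E)-1-[(4R)-4-{[tert-butyl(dimethyl)silyl]oxy}-2,6,6-trimethylcyclohex-1-en-1-yl]-3-methylpenta-1,4-dien-3-ol (both C3 epimers of the pentadienol)
Conditions: 13, THF, −20 → 0 °C; then aq NH4Cl
Reagents that add atoms: vinylmagnesium bromide (13), C=C[Mg]Br
Why: Grignard 1,2-addition to the dienone carbonyl, the classical vinylation of ionone-type ketones; the new carbinol carbon C9 forms as both epimers, which does not matter because it becomes sp2 in step 8.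

Step 8
Reactants: 14 (1E)-1-[(4R)-4-{[tert-butyl(dimethyl)silyl]oxy}-2,6,6-trimethylcyclohex-1-en-1-yl]-3-methylpenta-1,4-dien-3-ol
Product: 15 {(2E,4E)-5-[(4R)-4-hydroxy-2,6,6-trimethylcyclohex-1-en-1-yl]-3-methylpenta-2,4-dien-1-yl}triphenylphosphonium bromide
Conditions: PPh3 (1.1 equiv), 48% aq HBr (1.5 equiv), MeOH, 0 °C → rt; crystallisation
Reagents that add atoms: triphenylphosphine, c1ccc(cc1)P(c1ccccc1)c1ccccc1; hydrogen bromide, Br
Why: Acid-mediated allylic transposition (SN1'): the tertiary doubly allylic alcohol ionises to a delocalised cation that PPh3 captures at the unhindered terminus C11, the 7E,9E salt being the thermodynamic isomer that crystallises, and the excess methanolic HBr removes the silyl ether in the same pot.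

Step 9
Reactants: 15 {(2E,4E)-5-[(4R)-4-hydroxy-2,6,6-trimethylcyclohex-1-en-1-yl]-3-methylpenta-2,4-dien-1-yl}triphenylphosphonium bromide; 16 (2E,4E,6E)-2,7-dimethylocta-2,4,6-trienedial
Product: 17 (3R)-3-hydroxy-12'-apo-beta-caroten-12'-al, (2E,4E,6E,8E,10E,12E)-13-[(4R)-4-hydroxy-2,6,6-trimethylcyclohex-1-en-1-yl]-2,7,11-trimethyltrideca-2,4,6,8,10,12-hexaenal
Conditions: 16 (3 equiv), NaOMe (slow addition), CH2Cl2/MeOH, 0 °C → rt; then EtOAc, reflux
Reagents that add atoms: (2E,4E,6E)-2,7-dimethylocta-2,4,6-trienedial (16), O=C/C(C)=C/C=C/C=C(C)/C=O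
Why: Wittig olefination: the allylic ylide generated in the presence of a threefold excess of the dialdehyde reacts at one formyl group only, and the hindered 11Z isomer formed beside the 11E isomer is converted into the all-E aldehyde on heating.

Step 10
Reactants: 18 (R)-α-ionone; 19 triethyl phosphonoacetate
Product: 20 ethyl (2E,4E)-3-methyl-5-[(1R)-2,6,6-trimethylcyclohex-2-en-1-yl]penta-2,4-dienoate
Conditions: 19, NaH, THF, 0 °C → rt
Reagents that add atoms: triethyl phosphonoacetate (19), CCOC(=O)CP(=O)(OCC)OCC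
Why: Horner–Wadsworth–Emmons olefination of the methyl ketone, which places the ester trans to the larger alkenyl branch (the minor 2Z isomer is removed by chromatography); the phosphonate anion is too weak a base to deprotonate C6', so the stereocenter of 18 is kept.

Step 11
Reactants: 20 ethyl (2E,4E)-3-methyl-5-[(1R)-2,6,6-trimethylcyclohex-2-en-1-yl]penta-2,4-dienoate
Product: 21 ethyl (2E,4E)-3-methyl-5-[(1R)-2,6,6-trimethyl-4-oxocyclohex-2-en-1-yl]penta-2,4-dienoate
Conditions: t-BuOOH (70% aq, 5 equiv), Rh2(C6H10NO)4 (dirhodium tetrakis(caprolactamate), 1 mol%), 1,2-dichloroethane, 40 °C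
Reagents that add atoms: tert-butyl hydroperoxide, CC(C)(C)OO
Why: Radical allylic oxidation with t-BuOOH under dirhodium catalysis: the ring CH2 (C3') is the only unhindered secondary allylic position, the tertiary C6'–H being screened by the gem-dimethyl group and the side chain, and the base-free medium avoids epimerisation of C6' in the enone formed.

Step 12
Reactants: 21 ethyl (2E,4E)-3-methyl-5-[(1R)-2,6,6-trimethyl-4-oxocyclohex-2-en-1-yl]penta-2,4-dienoate
Product: 22 ethyl (2E,4E)-5-[(1R,4R)-4-hydroxy-2,6,6-trimethylcyclohex-2-en-1-yl]-3-methylpenta-2,4-dienoate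
Conditions: (S)-2-methyl-CBS-oxazaborolidine (0.2 equiv), catecholborane, toluene, −78 °C; then MeOH, aq NaHCO3
Reagents that add atoms: none
Why: Corey–Bakshi–Shibata reduction under catalyst control: the ketone binds with the alkenyl carbon C4' as the large group and C2'H2 as the small one, so that the (S)-oxazaborolidine delivers hydride to the face that gives the 3'R carbinol, trans to the C6' side chain, while ester and alkenes are untouched.

Step 13
Reactants: 22 ethyl (2E,4E)-5-[(1R,4R)-4-hydroxy-2,6,6-trimethylcyclohex-2-en-1-yl]-3-methylpenta-2,4-dienoate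
Product: 23 ethyl (2E,4E)-5-[(1R,4R)-4-{[tert-butyl(dimethyl)silyl]oxy}-2,6,6-trimethylcyclohex-2-en-1-yl]-3-methylpenta-2,4-dienoate
Conditions: TBSCl, imidazole, DMF, rt
Reagents that add atoms: tert-butyldimethylsilyl chloride, CC(C)(C)[Si](C)(C)Cl
Why: Standard silylation; it masks the ring allylic alcohol during the ester reduction and the bromination, and fluoride removes it later without acid.

Step 14
Reactants: 23 ethyl (2E,4E)-5-[(1R,4R)-4-{[tert-butyl(dimethyl)silyl]oxy}-2,6,6-trimethylcyclohex-2-en-1-yl]-3-methylpenta-2,4-dienoate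
Product: 24 (2E,4E)-5-[(1R,4R)-4-{[tert-butyl(dimethyl)silyl]oxy}-2,6,6-trimethylcyclohex-2-en-1-yl]-3-methylpenta-2,4-dien-1-ol
Conditions: iBu2AlH (2.5 equiv), CH2Cl2, −78 °C; then aq potassium sodium tartrate (KNaC4H4O6)
Reagents that add atoms: none
Why: iBu2AlH reduction of the conjugated ester to the allylic alcohol at low temperature, with no conjugate reduction and no effect on the silyl ether.

Step 15
Reactants: 24 (2E,4E)-5-[(1R,4R)-4-{[tert-butyl(dimethyl)silyl]oxy}-2,6,6-trimethylcyclohex-2-en-1-yl]-3-methylpenta-2,4-dien-1-ol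
Product: 26 {(2E,4E)-5-[(1R,4R)-4-{[tert-butyl(dimethyl)silyl]oxy}-2,6,6-trimethylcyclohex-2-en-1-yl]-3-methylpenta-2,4-dien-1-yl}triphenylphosphonium bromide, via allylic bromide 25 (not isolated)
Conditions: CBr4 (1.1 equiv), PPh3 (1.1 equiv), CH2Cl2, 0 °C; then PPh3 (1.2 equiv), rt
Reagents that add atoms: carbon tetrabromide, BrC(Br)(Br)Br; triphenylphosphine, c1ccc(cc1)P(c1ccccc1)c1ccccc1
Why: Appel bromination followed by SN2 quaternisation of the labile dienyl bromide with PPh3, all under neutral conditions, so that neither the allylic silyl ether at C3' nor C6' is disturbed.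

Step 16
Reactants: 17 (3R)-3-hydroxy-12'-apo-beta-caroten-12'-al; 26 {(2E,4E)-5-[(1R,4R)-4-{[tert-butyl(dimethyl)silyl]oxy}-2,6,6-trimethylcyclohex-2-en-1-yl]-3-methylpenta-2,4-dien-1-yl}triphenylphosphonium bromide
Product: 27 (3R,3'R,6'R)-3'-{[tert-butyl(dimethyl)silyl]oxy}-beta,epsilon-caroten-3-ol
Conditions: NaOMe, CH2Cl2/MeOH, 0 °C → rt; then EtOAc, reflux, dark
Reagents that add atoms: none
Why: Wittig olefination forming C11'=C12': the ylide charge is spread over C11', C9' and C7' only, so C6' keeps its configuration, the free 3-OH is tolerated, and heating converts the 11'Z isomer into all-E material.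

Step 17
Reactants: 27 (3R,3'R,6'R)-3'-{[tert-butyl(dimethyl)silyl]oxy}-beta,epsilon-caroten-3-ol
Product: 28 lutein, (3R,3'R,6'R)-beta,epsilon-carotene-3,3'-diol
Conditions: Bu4NF, THF, 0 °C → rt, argon, dark
Reagents that add atoms: none
Why: Fluoride-mediated desilylation, chosen because the allylic 3'-carbinol and the polyene would not tolerate acid.

Step 18
Reactants: 28 lutein; 29 palmitoyl chloride
Product: 30 helenien, (3R,3'R,6'R)-beta,epsilon-carotene-3,3'-diyl dihexadecanoate
Conditions: 29 (3 equiv), pyridine, DMAP (cat.), CH2Cl2, 0 °C → rt, dark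
Reagents that add atoms: palmitoyl chloride (29), CCCCCCCCCCCCCCCC(=O)Cl
Why: Acylation of both secondary alcohols by the acid chloride with nucleophilic catalysis (DMAP); the C–O bonds at C3 and C3' are not broken, so both configurations are retained.

Compound list
1 | 2,2-dimethylpent-4-enal | C=CCC(C)(C)C=O | starting material
2 | dimethyl (1-diazo-2-oxopropyl)phosphonate | COP(=O)(OC)C(=[N+]=[N-])C(C)=O | starting material
3 | 3,3-dimethylhex-5-en-1-yne | C#CC(C)(C)CC=C | intermediate
4 | 3-(2,2-dimethylbut-3-yn-1-yl)-1,2,4-trioxolane (secondary ozonide, racemic) | C#CC(C)(C)CC1OCOO1 | intermediate (not isolated)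
5 | 3,3-dimethylpent-4-ynal | C#CC(C)(C)CC=O | intermediate
6 | 2-methylallylmagnesium chloride | CC(=C)C[Mg]Cl | starting material
7 | (R)-2,6,6-trimethyloct-1-en-7-yn-4-yl bis[(+)-isopinocampheyl]borinate (Ipc from (−)-α-pinene) | C#CC(C)(C)C[C@H](OB([C@@H]1[C@@H](C)[C@@H]2C[C@H](C1)C2(C)C)[C@@H]1[C@@H](C)[C@@H]2C[C@H](C1)C2(C)C)CC(C)=C | intermediate (not isolated)
8 | (R)-2,6,6-trimethyloct-1-en-7-yn-4-ol | C#CC(C)(C)C[C@H](O)CC(C)=C | intermediate
9 | tert-butyldimethyl{[(4R)-2,6,6-trimethyloct-1-en-7-yn-4-yl]oxy}silane | CC(C)(C)[Si](C)(C)O[C@@H](CC(C)(C)C#C)CC(C)=C | intermediate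
10 | tert-butyldimethyl{[(1R)-3,5,5-trimethyl-4-vinylcyclohex-3-en-1-yl]oxy}silane | CC(C)(C)[Si](C)(C)O[C@@H]1CC(C)=C(C=C)C(C)(C)C1 | intermediate
11 | but-3-en-2-one | CC(=O)C=C | starting material
12 | (3E)-4-[(4R)-4-{[tert-butyl(dimethyl)silyl]oxy}-2,6,6-trimethylcyclohex-1-en-1-yl]but-3-en-2-one | CC(C)(C)[Si](C)(C)O[C@@H]1CC(C)=C(/C=C/C(C)=O)C(C)(C)C1 | intermediate
13 | vinylmagnesium bromide | C=C[Mg]Br | starting material
14 | (1E)-1-[(4R)-4-{[tert-butyl(dimethyl)silyl]oxy}-2,6,6-trimethylcyclohex-1-en-1-yl]-3-methylpenta-1,4-dien-3-ol (both carbinol epimers) | CC(C)(C)[Si](C)(C)O[C@@H]1CC(C)=C(/C=C/C(C)(O)C=C)C(C)(C)C1 | intermediate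
15 | {(2E,4E)-5-[(4R)-4-hydroxy-2,6,6-trimethylcyclohex-1-en-1-yl]-3-methylpenta-2,4-dien-1-yl}triphenylphosphonium bromide | [Br-].O[C@@H]1CC(C)=C(/C=C/C(C)=C/C[P+](c2ccccc2)(c2ccccc2)c2ccccc2)C(C)(C)C1 | intermediate
16 | (2E,4E,6E)-2,7-dimethylocta-2,4,6-trienedial | O=C/C(C)=C/C=C/C=C(C)/C=O | starting material
17 | (3R)-3-hydroxy-12'-apo-beta-caroten-12'-al | O[C@@H]1CC(C)=C(/C=C/C(C)=C/C=C/C(C)=C/C=C/C=C(C)/C=O)C(C)(C)C1 | intermediate
18 | (R)-α-ionone, (3E)-4-[(1R)-2,6,6-trimethylcyclohex-2-en-1-yl]but-3-en-2-one | CC(=O)/C=C/[C@H]1C(C)=CCCC1(C)C | starting material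
19 | triethyl phosphonoacetate | CCOC(=O)CP(=O)(OCC)OCC | starting material
20 | ethyl (2E,4E)-3-methyl-5-[(1R)-2,6,6-trimethylcyclohex-2-en-1-yl]penta-2,4-dienoate | CCOC(=O)/C=C(C)/C=C/[C@H]1C(C)=CCCC1(C)C | intermediate
21 | ethyl (2E,4E)-3-methyl-5-[(1R)-2,6,6-trimethyl-4-oxocyclohex-2-en-1-yl]penta-2,4-dienoate | CCOC(=O)/C=C(C)/C=C/[C@H]1C(C)=CC(=O)CC1(C)C | intermediate
22 | ethyl (2E,4E)-5-[(1R,4R)-4-hydroxy-2,6,6-trimethylcyclohex-2-en-1-yl]-3-methylpenta-2,4-dienoate | CCOC(=O)/C=C(C)/C=C/[C@H]1C(C)=C[C@H](O)CC1(C)C | intermediate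
23 | ethyl (2E,4E)-5-[(1R,4R)-4-{[tert-butyl(dimethyl)silyl]oxy}-2,6,6-trimethylcyclohex-2-en-1-yl]-3-methylpenta-2,4-dienoate | CCOC(=O)/C=C(C)/C=C/[C@H]1C(C)=C[C@H](O[Si](C)(C)C(C)(C)C)CC1(C)C | intermediate
24 | (2E,4E)-5-[(1R,4R)-4-{[tert-butyl(dimethyl)silyl]oxy}-2,6,6-trimethylcyclohex-2-en-1-yl]-3-methylpenta-2,4-dien-1-ol | OC/C=C(C)/C=C/[C@H]1C(C)=C[C@H](O[Si](C)(C)C(C)(C)C)CC1(C)C | intermediate
25 | {[(1R,4R)-4-[(1E,3E)-5-bromo-3-methylpenta-1,3-dien-1-yl]-3,5,5-trimethylcyclohex-2-en-1-yl]oxy}(tert-butyl)dimethylsilane | BrC/C=C(C)/C=C/[C@H]1C(C)=C[C@H](O[Si](C)(C)C(C)(C)C)CC1(C)C | intermediate (not isolated)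
26 | {(2E,4E)-5-[(1R,4R)-4-{[tert-butyl(dimethyl)silyl]oxy}-2,6,6-trimethylcyclohex-2-en-1-yl]-3-methylpenta-2,4-dien-1-yl}triphenylphosphonium bromide | [Br-].c1ccccc1[P+](c1ccccc1)(c1ccccc1)C/C=C(C)/C=C/[C@H]1C(C)=C[C@H](O[Si](C)(C)C(C)(C)C)CC1(C)C | intermediate
27 | (3R,3'R,6'R)-3'-{[tert-butyl(dimethyl)silyl]oxy}-beta,epsilon-caroten-3-ol | O[C@@H]1CC(C)=C(/C=C/C(C)=C/C=C/C(C)=C/C=C/C=C(C)/C=C/C=C(C)/C=C/[C@H]2C(C)=C[C@H](O[Si](C)(C)C(C)(C)C)CC2(C)C)C(C)(C)C1 | intermediate
28 | lutein, (3R,3'R,6'R)-beta,epsilon-carotene-3,3'-diol | O[C@@H]1CC(C)=C(/C=C/C(C)=C/C=C/C(C)=C/C=C/C=C(C)/C=C/C=C(C)/C=C/[C@H]2C(C)=C[C@H](O)CC2(C)C)C(C)(C)C1 | intermediate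
29 | palmitoyl chloride (hexadecanoyl chloride) | CCCCCCCCCCCCCCCC(=O)Cl | starting material
30 | helenien, (3R,3'R,6'R)-beta,epsilon-carotene-3,3'-diyl dihexadecanoate | CCCCCCCCCCCCCCCC(=O)O[C@@H]1CC(C)=C(/C=C/C(C)=C/C=C/C(C)=C/C=C/C=C(C)/C=C/C=C(C)/C=C/[C@H]2C(C)=C[C@H](OC(=O)CCCCCCCCCCCCCCC)CC2(C)C)C(C)(C)C1 | target

Total step count: 18 steps.
Longest linear sequence: 12 steps (steps 1 to 9, then 16 to 18); the epsilon branch (steps 10 to 15) joins at step 16.

Steps most likely to fail

1. Step 5. The carbene may not be handed over to the hindered 1,1-disubstituted alkene, so that the alkyne is used up by cross-metathesis with ethylene, the ring closes in the endo sense, or turnover stops before the fully substituted alkene forms. The fallback sets out from 9 and comes back at 10. It keeps the fully substituted alkene out of the metathesis event and makes the C6–C7 bond by cross-coupling. Semi-hydrogenation of the alkyne (H2, Pd/CaCO3 poisoned with Pb(OAc)2, quinoline, hexane) should give tert-butyldimethyl{[(4R)-2,6,6-trimethylocta-1,7-dien-4-yl]oxy}silane F1. Ordinary ring-closing diene metathesis (RuCl2(=CHPh)(PCy3)(H2IMes), CH2Cl2, 40 °C) then forms only a trisubstituted alkene and should give tert-butyldimethyl{[(1R)-3,5,5-trimethylcyclohex-3-en-1-yl]oxy}silane F2. Hydroboration–oxidation (BH3·THF; NaOH, H2O2) places oxygen on C6 to give (4R)-4-[(tert-butyldimethylsilyl)oxy]-2,2,6-trimethylcyclohexan-1-ol F3, and Dess–Martin oxidation gives (4R)-4-[(tert-butyldimethylsilyl)oxy]-2,2,6-trimethylcyclohexan-1-one F4. This ketone can enolise on one side only, so LiN(iPr)2 and PhNTf2 should give (4R)-4-[(tert-butyldimethylsilyl)oxy]-2,6,6-trimethylcyclohex-1-en-1-yl trifluoromethanesulfonate F5. Stille coupling with tributyl(vinyl)stannane (Pd(PPh3)4, LiCl, THF, reflux) returns to 10.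

2. Step 6. Exchange at the crowded vinyl group may be too slow, the catalyst being spent on self-metathesis of the enone. The fallback sets out from 10 and comes back at 12, building C7=C8 by carbonyl condensation. Oxidative cleavage of the only unhindered alkene (K2OsO4·2H2O cat., NaIO4, 2,6-lutidine, dioxane/water) should give (4R)-4-[(tert-butyldimethylsilyl)oxy]-2,6,6-trimethylcyclohex-1-ene-1-carbaldehyde F6. Aldol condensation with acetone (aq NaOH, acetone, rt) then gives the E enone 12.

3. Step 12. Facial selectivity at the ring ketone may be poor if the ring's own bias works against the catalyst. The fallback sets out from 21 and comes back at 22, replacing catalyst control by separation and inversion. Luche reduction (NaBH4, CeCl3·7H2O, MeOH, −78 °C) gives 22 together with its epimer ethyl (2E,4E)-5-[(1R,4S)-4-hydroxy-2,6,6-trimethylcyclohex-2-en-1-yl]-3-methylpenta-2,4-dienoate F7, and the two are separated by chromatography. Mitsunobu reaction of the epimer (4-nitrobenzoic acid, PPh3, diisopropyl azodicarboxylate, THF, 0 °C) inverts C3' and gives (1R,4R)-4-[(1E,3E)-5-ethoxy-3-methyl-5-oxopenta-1,3-dien-1-yl]-3,5,5-trimethylcyclohex-2-en-1-yl 4-nitrobenzoate F8. Ethanolysis (K2CO3, EtOH, rt) converts this into more 22.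

Further compounds
F1 | step 5 | tert-butyldimethyl{[(4R)-2,6,6-trimethylocta-1,7-dien-4-yl]oxy}silane | CC(C)(C)[Si](C)(C)O[C@@H](CC(C)(C)C=C)CC(C)=C
F2 | step 5 | tert-butyldimethyl{[(1R)-3,5,5-trimethylcyclohex-3-en-1-yl]oxy}silane | CC(C)(C)[Si](C)(C)O[C@@H]1CC(C)=CC(C)(C)C1
F3 | step 5 | (4R)-4-[(tert-butyldimethylsilyl)oxy]-2,2,6-trimethylcyclohexan-1-ol (epimers at C1 and C6) | CC(C)(C)[Si](C)(C)O[C@@H]1CC(C)C(O)C(C)(C)C1
F4 | step 5 | (4R)-4-[(tert-butyldimethylsilyl)oxy]-2,2,6-trimethylcyclohexan-1-one (epimers at C6) | CC(C)(C)[Si](C)(C)O[C@@H]1CC(C)C(=O)C(C)(C)C1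
F5 | step 5 | (4R)-4-[(tert-butyldimethylsilyl)oxy]-2,6,6-trimethylcyclohex-1-en-1-yl trifluoromethanesulfonate | CC(C)(C)[Si](C)(C)O[C@@H]1CC(C)=C(OS(=O)(=O)C(F)(F)F)C(C)(C)C1
F6 | step 6 | (4R)-4-[(tert-butyldimethylsilyl)oxy]-2,6,6-trimethylcyclohex-1-ene-1-carbaldehyde | CC(C)(C)[Si](C)(C)O[C@@H]1CC(C)=C(C=O)C(C)(C)C1
F7 | step 12 | ethyl (2E,4E)-5-[(1R,4S)-4-hydroxy-2,6,6-trimethylcyclohex-2-en-1-yl]-3-methylpenta-2,4-dienoate | CCOC(=O)/C=C(C)/C=C/[C@H]1C(C)=C[C@@H](O)CC1(C)C
F8 | step 12 | (1R,4R)-4-[(1E,3E)-5-ethoxy-3-methyl-5-oxopenta-1,3-dien-1-yl]-3,5,5-trimethylcyclohex-2-en-1-yl 4-nitrobenzoate | CCOC(=O)/C=C(C)/C=C/[C@H]1C(C)=C[C@H](OC(=O)c2ccc(cc2)[N+]([O-])=O)CC1(C)C
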